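**Strategy.** The route rests on cutting ring B at O–C4 and C4–C10. C4 carries the ring B ether oxygen, quaternary C10 and two carbonyl-level carbons (lactone C5 and the future carbinol C3), so it is brought in as the carbene of dimethyl diazomalonate. In one operation the carbene is captured by the oxygen of a 2-alkenyl oxetane and the ylide rearranges [2,3]: O–C4 and C4–C10 form, the four-membered ring grows into ring B, and the oxetane stereocentre is relayed to C10. The precursor is an (S)-2,2-dimethyloxetane (O–C6 bond in place) bearing an (E)-2-methyl-3-silyloxypropenyl arm (C9=C10, C11). Numbering: ring A = C1(OAc)–C2–C3–C4–C10–C11(OBz); ring B = C4–O–C6–C7=C8–C9–C10; ring C = C4–C5(=O)–O–C9–C10.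

Key step: step 9

Remark: the C11 silyl group is taken as triisopropylsilyl (its bulk should keep the carbenoid off the allylic ether oxygen, sharpen the facial bias of step 10 and survive the hydroxide of step 10); dialdehyde 23 is drawn open although it should rest mainly as the lactol between C3–OH and the C11 aldehyde.

Step 1
Reactants: 1 (R)-benzyl glycidyl ether
Product: 2 (2R)-1-(benzyloxy)-4-methylpent-4-en-2-ol
Conditions: CH2=C(Me)MgBr, CuI (10 mol%), THF, −30 to 0 °C; NH4Cl work-up
Reagents that add atoms: isopropenylmagnesium bromide, CC(=C)[Mg]Br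
Why: Copper-catalysed Grignard opening of a terminal epoxide at its unsubstituted carbon; the stereocentre comes from the chiral pool and is not touched.

Step 2
Reactants: 2 (2R)-1-(benzyloxy)-4-methylpent-4-en-2-ol
Product: 3 (2R)-1-(benzyloxy)-4-methylpentane-2,4-diol
Conditions: Co(acac)2 (cat.), PhSiH3, O2 (1 atm), THF, rt
Reagents that add atoms: dioxygen, O=O
Why: Mukaiyama hydration (hydrogen-atom transfer to the 1,1-disubstituted olefin, then trapping by O2) should give the Markovnikov tertiary alcohol without affecting the carbinol centre.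

Step 3
Reactants: 3 (2R)-1-(benzyloxy)-4-methylpentane-2,4-diol
Product: 5 (2S)-2-[(benzyloxy)methyl]-4,4-dimethyloxetane, via secondary mesylate 4 (not isolated)
Conditions: MsCl, Et3N, CH2Cl2, −10 °C; then KOtBu, THF, 0 °C to rt
Reagents that add atoms: methanesulfonyl chloride, CS(=O)(=O)Cl (its atoms stay only in 4)
Why: Only the secondary hydroxyl is sulfonylated and the tertiary alkoxide then closes the ring by intramolecular Williamson etherification (4-exo-tet SN2), inverting the carbinol centre from R to S; the leaving group sits on a non-allylic carbon, which should keep ionisation and fragmentation down.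

Step 4
Reactants: 5 (2S)-2-[(benzyloxy)methyl]-4,4-dimethyloxetane
Product: 6 (2S)-(4,4-dimethyloxetan-2-yl)methanol
Conditions: H2 (1 atm), Pd on carbon (Pd/C), EtOAc, rt
Reagents that add atoms: none
Why: Hydrogenolysis of the benzyl ether under neutral conditions, to which the oxetane is inert.

Step 5
Reactants: 6 (2S)-(4,4-dimethyloxetan-2-yl)methanol
Product: 8 ethyl (2E)-3-[(2S)-4,4-dimethyloxetan-2-yl]-2-methylprop-2-enoate, via oxetane aldehyde 7 (not isolated)
Conditions: IBX, DMSO, rt; then Ph3P=C(Me)CO2Et, rt
Reagents that add atoms: ethyl 2-(triphenylphosphoranylidene)propanoate, CCOC(=O)C(C)=P(c1ccccc1)(c1ccccc1)c1ccccc1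
Why: One-pot IBX oxidation and Wittig olefination; the stabilised ylide should give the E trisubstituted enoate and traps the volatile, epimerisable α-alkoxy aldehyde as it forms.

Step 6
Reactants: 8 ethyl (2E)-3-[(2S)-4,4-dimethyloxetan-2-yl]-2-methylprop-2-enoate
Product: 9 (2E)-3-[(2S)-4,4-dimethyloxetan-2-yl]-2-methylprop-2-en-1-ol
Conditions: i-Bu2AlH, CH2Cl2, −78 °C
Reagents that add atoms: none
Why: 1,2-Reduction of the enoate to the allylic alcohol; olefin geometry and oxetane are unaffected.

Step 7
Reactants: 9 (2E)-3-[(2S)-4,4-dimethyloxetan-2-yl]-2-methylprop-2-en-1-ol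
Product: 10 (4S)-2,2-dimethyl-4-[(1E)-2-methyl-3-(triisopropylsilyloxy)prop-1-en-1-yl]oxetane
Conditions: TIPSCl, imidazole, DMF, rt
Reagents that add atoms: chlorotriisopropylsilane, CC(C)[Si](Cl)(C(C)C)C(C)C
Why: Standard silylation of a primary allylic alcohol.

Step 8
Reactants: 11 dimethyl malonate
Product: 12 dimethyl diazomalonate
Conditions: 4-acetamidobenzenesulfonyl azide, Et3N, MeCN, 0 °C to rt
Reagents that add atoms: 4-acetamidobenzenesulfonyl azide, CC(=O)Nc1ccc(cc1)S(=O)(=O)N=[N+]=[N-]
Why: Regitz diazo transfer to the activated methylene.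

Step 9
Reactants: 10 (4S)-2,2-dimethyl-4-[(1E)-2-methyl-3-(triisopropylsilyloxy)prop-1-en-1-yl]oxetane; 12 dimethyl diazomalonate
Product: 14 dimethyl (3R)-3,7,7-trimethyl-3-[(triisopropylsilyloxy)methyl]-2,3,6,7-tetrahydrooxepine-2,2-dicarboxylate, via oxonium ylide 13 (not isolated)
Conditions: Rh2(OAc)4 (2 mol%), ClCH2CH2Cl, 70 °C, 12 added slowly
Reagents that add atoms: none
Why: Proposed new method: the electrophilic rhodium carbenoid from 12 is captured by the oxetane oxygen of 10 to give ylide 13, whose malonate carbon attacks C10 through a five-membered envelope transition state while the strained allylic O–C8 bond breaks ([2,3] sigmatropic shift). The closest known reaction types are the [2,3] rearrangement of allyl ether oxonium ylides made with diazomalonate carbenoids and the carbenoid ring expansion of oxetanes to tetrahydrofurans. Ring B closes by three-atom ring expansion of the oxetane (four to seven members); the ring can only hold a cis C8=C9 olefin, which forces C7 syn to C10 in the transition state with the C10 methyl pointing inwards. C10 is set by suprafacial transfer from the (S) centre C8: with the E olefin the carbon is delivered to the olefin face that carries the oxetane oxygen, which should give (R)-C10 as in the target. The step needs the [2,3] shift to beat the [1,2] shift, O-alkylation of the malonate enolate (1,4-dioxepine), cyclopropanation and ylide formation at the silyl ether oxygen; the allylic C–O bond held over the π system, the release of ring strain, the hindered trisubstituted olefin and the bulky triisopropylsilyl group are what should secure this.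

Step 10
Reactants: 14 oxepene diester
Product: 16 iodolactone acid (8-iodo ring B bridged by the lactone C4–C5(=O)–O–C9 with CO2H on C4), via dicarboxylic acid 15 (not isolated)
Conditions: KOH, MeOH/H2O, 65 °C; then NaHCO3, I2, KI, THF/H2O, 0 °C; aq. HCl work-up
Reagents that add atoms: potassium hydroxide, [K+].[OH-]; iodine, II
Why: Saponification to the malonate dianion and iodolactonisation (5-exo, anti addition) in which the carboxylate cis to the larger C10 substituent CH2OTIPS should close onto C9 while iodine takes the face of the C10 methyl, because the bicyclic transition state puts the C10 group that is cis to the iodonium over the iodinated four-atom bridge and the other one over the flat lactone; this sets C4 and C9 (and transient C8).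

Step 11
Reactants: 16 iodolactone acid
Product: 17 lactone acid with C7=C8 (rings B and C complete; CO2H on C4; CH2OTIPS and Me on C10)
Conditions: DBU, toluene, 60 °C; aq. HCl work-up
Reagents that add atoms: none
Why: E2 dehydroiodination; only a C7 hydrogen can be anti to iodine (H9 is cis to it), so the olefin should form at C7=C8, and the C4 carboxylate lies on the iodine face and cannot displace it.

Step 12
Reactants: 17 lactone acid
Product: 19 vinyl ketone (C4–C(=O)–CH=CH2; the ketone carbon is C3 and the vinyl carbons are C2 and C1), via acid chloride 18 (not isolated)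
Conditions: (COCl)2, DMF (cat.), CH2Cl2, 0 °C to rt; then Bu3SnCH=CH2, Pd2(dba)3 (2.5 mol%), P(2-furyl)3, THF, 45 °C
Reagents that add atoms: tributyl(vinyl)stannane, C=C[Sn](CCCC)(CCCC)CCCC; oxalyl chloride, O=C(Cl)C(=O)Cl (chlorine stays only in 18)
Why: Acyl Stille coupling makes the ketone without touching the lactone; C4 is a bridgehead, so neither ketene formation nor retro-Claisen cleavage through a C4 enolate is open.

Step 13
Reactants: 19 vinyl ketone
Product: 20 tertiary allylic alcohol (C3 with Me, OH and vinyl)
Conditions: MeMgBr, CeCl3, THF, −78 °C; NH4Cl work-up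
Reagents that add atoms: methylmagnesium bromide, C[Mg]Br
Why: 1,2-Addition of the organocerium reagent to the non-enolisable enone; C3 should be set by Felkin–Anh (Cornforth) control, the methyl coming in anti to the C4–O bond and past the lactone carbonyl C5 instead of quaternary C10 (a chelate between ketone and lactone carbonyl predicts the same face), which gives the C3 configuration of the target.

Step 14
Reactants: 20 tertiary allylic alcohol
Product: 21 diol (C1 primary alcohol; C3 tertiary alcohol; C11 still silylated)
Conditions: 9-BBN, THF, 0 °C to rt; then H2O2, pH 7 phosphate buffer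
Reagents that add atoms: hydrogen peroxide, OO
Why: Anti-Markovnikov hydroboration–oxidation of the monosubstituted vinyl group; 9-BBN should leave the hindered ring olefin C7=C8 and the lactone alone.

Step 15
Reactants: 21 diol
Product: 22 triol (C1–OH, C3–OH, C11–OH)
Conditions: HF·pyridine, pyridine, THF, 0 °C to rt
Reagents that add atoms: none
Why: Desilylation under mildly acidic fluoride conditions, which avoids an alkoxide at C11 that could attack the lactone.

Step 16
Reactants: 22 triol
Product: 23 dialdehyde (C1 and C11 aldehydes; C3–OH free)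
Conditions: (COCl)2, DMSO, CH2Cl2, −78 °C; then Et3N, −78 to 0 °C
Reagents that add atoms: none
Why: Swern oxidation of both primary alcohols; the activated DMSO is consumed before the aldehydes are released, so the lactol of C3–OH with the C11 aldehyde should not be oxidised further.

Step 17
Reactants: 23 dialdehyde
Product: 24 acyloin (ring A closed; C1 ketone; C11–OH cis to the C10 methyl)
Conditions: 2-(pentafluorophenyl)-6,7-dihydro-5H-pyrrolo[2,1-c][1,2,4]triazol-2-ium tetrafluoroborate (10 mol%), i-Pr2NEt, CH2Cl2, rt, high dilution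
Reagents that add atoms: none
Why: Intramolecular crossed benzoin reaction in which the carbene adds to the unhindered C1 aldehyde and the Breslow intermediate attacks the neopentyl C11 aldehyde (six-membered ring); in the chair-like transition state the azolium group on C1 must be equatorial (the axial site lies between the C3 and C10 methyls), its hydroxyl is axial and hydrogen-bonds to the aldehyde oxygen, which is therefore equatorial and ends up cis to the C10 methyl, also the more stable epimer.

Step 18
Reactants: 24 acyloin
Product: 25 C11 benzoate (C1 ketone)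
Conditions: BzCl, pyridine, DMAP (cat.), CH2Cl2, 0 °C to rt
Reagents that add atoms: benzoyl chloride, O=C(Cl)c1ccccc1
Why: Acylation of the only secondary hydroxyl; the tertiary C3–OH should not react.

Step 19
Reactants: 25 C11 benzoate
Product: 26 C1 alcohol (C1–OH cis to C11–OBz and trans to C3–OH)
Conditions: Me4NBH(OAc)3, MeCN/AcOH, −30 °C
Reagents that add atoms: none
Why: Evans–Saksena directed reduction of the β-hydroxy ketone; hydride is delivered from boron bound to C3–OH, on the face that is also the only open one (the other is blocked by the axial C3 and C10 methyls), so the new C1–OH should be anti to C3–OH.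

Step 20
Reactants: 26 C1 alcohol
Product: 27 target CNP0178319.3
Conditions: Ac2O, pyridine, DMAP (cat.), CH2Cl2, rt
Reagents that add atoms: acetic anhydride, CC(=O)OC(C)=O
Why: Acetylation of the secondary C1 hydroxyl; the tertiary C3–OH should stay free under these conditions.

**Compound list**

1 | (R)-benzyl glycidyl ether | C1[C@@H](O1)COCc2ccccc2 | starting material
2 | (2R)-1-(benzyloxy)-4-methylpent-4-en-2-ol | CC(=C)C[C@@H](O)COCc1ccccc1 | intermediate
3 | (2R)-1-(benzyloxy)-4-methylpentane-2,4-diol | CC(C)(O)C[C@@H](O)COCc1ccccc1 | intermediate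
4 | (2R)-1-(benzyloxy)-4-hydroxy-4-methylpentan-2-yl methanesulfonate (not isolated) | CC(C)(O)C[C@@H](OS(C)(=O)=O)COCc1ccccc1 | intermediate
5 | (2S)-2-[(benzyloxy)methyl]-4,4-dimethyloxetane | CC1(C)C[C@@H](COCc2ccccc2)O1 | intermediate
6 | (2S)-(4,4-dimethyloxetan-2-yl)methanol | CC1(C)C[C@@H](CO)O1 | intermediate
7 | (2S)-4,4-dimethyloxetane-2-carbaldehyde (not isolated) | CC1(C)C[C@@H](C=O)O1 | intermediate
8 | ethyl (2E)-3-[(2S)-4,4-dimethyloxetan-2-yl]-2-methylprop-2-enoate | CC1(C)C[C@@H](/C=C(\C)C(=O)OCC)O1 | intermediate
9 | (2E)-3-[(2S)-4,4-dimethyloxetan-2-yl]-2-methylprop-2-en-1-ol | CC1(C)C[C@@H](/C=C(\C)CO)O1 | intermediate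
10 | (4S)-2,2-dimethyl-4-[(1E)-2-methyl-3-(triisopropylsilyloxy)prop-1-en-1-yl]oxetane (key-step precursor) | CC1(C)C[C@@H](/C=C(\C)CO[Si](C(C)C)(C(C)C)C(C)C)O1 | intermediate
11 | dimethyl malonate | COC(=O)CC(=O)OC | starting material
12 | dimethyl diazomalonate | COC(=O)C(=[N+]=[N-])C(=O)OC | intermediate
13 | oxonium ylide of 10 with bis(methoxycarbonyl)carbene (not isolated) | COC(=O)[C-](C(=O)OC)[O+]1C(C)(C)C[C@H]1/C=C(\C)CO[Si](C(C)C)(C(C)C)C(C)C | intermediate
14 | dimethyl (3R)-3,7,7-trimethyl-3-[(triisopropylsilyloxy)methyl]-2,3,6,7-tetrahydrooxepine-2,2-dicarboxylate (ring B; gem-diester C4; C10 set; C8=C9) | COC(=O)C1(C(=O)OC)OC(C)(C)CC=C[C@]1(C)CO[Si](C(C)C)(C(C)C)C(C)C | intermediate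
15 | (3R)-3,7,7-trimethyl-3-[(triisopropylsilyloxy)methyl]-2,3,6,7-tetrahydrooxepine-2,2-dicarboxylic acid (not isolated) | OC(=O)C1(C(=O)O)OC(C)(C)CC=C[C@]1(C)CO[Si](C(C)C)(C(C)C)C(C)C | intermediate
16 | iodolactone acid: ring B bridged by the lactone C4–C5(=O)–O–C9, iodine on C8 trans to the lactone oxygen, CO2H on C4, Me and CH2OTIPS on C10 (C4, C9, C10 as in the target) | OC(=O)[C@]23OC(C)(C)C[C@@H](I)[C@H](OC2=O)[C@]3(C)CO[Si](C(C)C)(C(C)C)C(C)C | intermediate
17 | lactone acid: as 16 but with C7=C8 in place of the iodide | OC(=O)[C@]23OC(C)(C)C=C[C@H](OC2=O)[C@]3(C)CO[Si](C(C)C)(C(C)C)C(C)C | intermediate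
18 | acid chloride of 17 (not isolated) | ClC(=O)[C@]23OC(C)(C)C=C[C@H](OC2=O)[C@]3(C)CO[Si](C(C)C)(C(C)C)C(C)C | intermediate
19 | vinyl ketone: C4–C(=O)–CH=CH2 on the bicyclic lactone | C=CC(=O)[C@]23OC(C)(C)C=C[C@H](OC2=O)[C@]3(C)CO[Si](C(C)C)(C(C)C)C(C)C | intermediate
20 | tertiary allylic alcohol: C3 with Me, OH and vinyl, configured as in the target | C=C[C@](C)(O)[C@]23OC(C)(C)C=C[C@H](OC2=O)[C@]3(C)CO[Si](C(C)C)(C(C)C)C(C)C | intermediate
21 | diol: C3(Me)(OH)–CH2–CH2OH side chain, C11 as CH2OTIPS | OCC[C@](C)(O)[C@]23OC(C)(C)C=C[C@H](OC2=O)[C@]3(C)CO[Si](C(C)C)(C(C)C)C(C)C | intermediate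
22 | triol: as 21 with free C11–OH | OCC[C@](C)(O)[C@]23OC(C)(C)C=C[C@H](OC2=O)[C@]3(C)CO | intermediate
23 | dialdehyde: C1 and C11 as CHO, C3–OH free (open form of the lactol) | O=CC[C@](C)(O)[C@]23OC(C)(C)C=C[C@H](OC2=O)[C@]3(C)C=O | intermediate
24 | acyloin: tricyclic core with C1 ketone, C11–OH cis to the C10 methyl, C3–OH free | O=C1C[C@](C)(O)[C@]23OC(C)(C)C=C[C@H](OC2=O)[C@]3(C)[C@H]1O | intermediate
25 | C11 benzoate of 24 | O=C1C[C@](C)(O)[C@]23OC(C)(C)C=C[C@H](OC2=O)[C@]3(C)[C@H]1OC(=O)c1ccccc1 | intermediate
26 | C1 alcohol: deacetyl target (C1–OH cis to C11–OBz, trans to C3–OH) | O[C@H]1C[C@](C)(O)[C@]23OC(C)(C)C=C[C@H](OC2=O)[C@]3(C)[C@H]1OC(=O)c1ccccc1 | intermediate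
27 | CNP0178319.3 | CC(=O)O[C@H]1C[C@](C)(O)[C@]23OC(C)(C)C=C[C@H](OC2=O)[C@]3(C)[C@H]1OC(=O)c1ccccc1 | target

**Step count.** Total: 20 steps. Longest linear sequence: 19 steps (steps 1–7 and 9–20); step 8 is a one-step branch.

**Steps most likely to fail**

1. Step 9. The ylide may rearrange by a [1,2] shift or by O-alkylation of the malonate enolate instead of the [2,3] shift, the carbenoid may cyclopropanate the olefin, or bond formation between two fully substituted carbons may be too slow. The fallback uses known chemistry and gives up the chirality relay. It sets out from 12. The acyclic ether triisopropyl{[(2E)-2-methyl-4-[(2-methylpent-4-en-2-yl)oxy]but-2-en-1-yl]oxy}silane F1 would be made by Williamson etherification of 2-methylpent-4-en-2-ol (KH, THF) with (E)-4-bromo-2-methylbut-2-enyl triisopropylsilyl ether. Treated with 12 and Rh2(OAc)4, F1 should undergo the documented [2,3] rearrangement of an allyl ether oxonium ylide to give the racemic diene dimethyl 2-[(2-methylpent-4-en-2-yl)oxy]-2-[2-methyl-1-(triisopropylsilyloxy)but-3-en-2-yl]propanedioate F2. Ring-closing metathesis of F2 (second-generation Grubbs catalyst, CH2Cl2, 40 °C) would close ring B to 14 together with its enantiomer, dimethyl (3S)-3,7,7-trimethyl-3-[(triisopropylsilyloxy)methyl]-2,3,6,7-tetrahydrooxepine-2,2-dicarboxylate F3, which is removed on a chiral stationary phase. The route is rejoined at 14.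

2. Step 17. Intramolecular aldol reaction of the dialdehyde, carbene addition at the wrong aldehyde or isomerisation of the acyloin may compete. The fallback sets out from 23. Pinacol coupling with SmI2 (THF, t-BuOH, −78 °C) should close ring A to the cis-diol with both hydroxyls on the face away from the C10 methyl, F4. Oxidation of the less hindered C1 hydroxyl with 4-acetamido-2,2,6,6-tetramethyl-1-oxopiperidinium tetrafluoroborate would give the C11 epimer of acyloin 24, F5, and benzoylation (BzCl, pyridine, DMAP) its benzoate, the C11 epimer of 25, F6. Equilibration of this α-benzoyloxy ketone with DBU (cat.) to the equatorial epimer rejoins the route at 25.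

3. Step 10. Poor facial selectivity in the iodolactonisation (methyl against CH2OTIPS on C10) would give the lactone from the wrong carboxyl group. The fallback sets out from 14 and differentiates the two esters first. Bu4NF frees the C11 hydroxyl, which can only close onto the ester cis to it and should give the cis-fused γ-lactone methyl ester F7 (lactone C4–C5(=O)–O–C11). One equivalent of LiOH opens only the lactone, and the C5 carboxylate, now the only free one, is iodolactonised in the same flask (I2, NaHCO3) to the 8-iodo lactone methyl ester with free C11–OH, F8. Silylation (TIPSOTf, 2,6-lutidine) gives its triisopropylsilyl ether F9 and DBU the C7=C8 lactone methyl ester F10. KOH then acid hydrolyses the ester and lets the C5 acid, the only one that reaches O9, relactonise. The route is rejoined at 17.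

Further compounds
F1 | step 9 | triisopropyl{[(2E)-2-methyl-4-[(2-methylpent-4-en-2-yl)oxy]but-2-en-1-yl]oxy}silane | C=CCC(C)(C)OC/C=C(\C)CO[Si](C(C)C)(C(C)C)C(C)C
F2 | step 9 | dimethyl 2-[(2-methylpent-4-en-2-yl)oxy]-2-[2-methyl-1-(triisopropylsilyloxy)but-3-en-2-yl]propanedioate (racemic) | COC(=O)C(OC(C)(C)CC=C)(C(=O)OC)C(C)(C=C)CO[Si](C(C)C)(C(C)C)C(C)C
F3 | step 9 | dimethyl (3S)-3,7,7-trimethyl-3-[(triisopropylsilyloxy)methyl]-2,3,6,7-tetrahydrooxepine-2,2-dicarboxylate (enantiomer of 14) | COC(=O)C1(C(=O)OC)OC(C)(C)CC=C[C@@]1(C)CO[Si](C(C)C)(C(C)C)C(C)C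
F4 | step 17 | cis-diol: tricyclic core with C1–OH and C11–OH both trans to the C10 methyl, C3–OH free | O[C@@H]1C[C@](C)(O)[C@]23OC(C)(C)C=C[C@H](OC2=O)[C@]3(C)[C@@H]1O
F5 | step 17 | C11 epimer of acyloin 24 | O=C1C[C@](C)(O)[C@]23OC(C)(C)C=C[C@H](OC2=O)[C@]3(C)[C@@H]1O
F6 | step 17 | C11 epimer of benzoate 25 | O=C1C[C@](C)(O)[C@]23OC(C)(C)C=C[C@H](OC2=O)[C@]3(C)[C@@H]1OC(=O)c1ccccc1
F7 | step 10 | cis-fused γ-lactone methyl ester (lactone C4–C5(=O)–O–C11 on the oxepene; CO2Me on C4; C8=C9) | COC(=O)[C@]23OC(C)(C)CC=C[C@]3(C)COC2=O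
F8 | step 10 | 8-iodo lactone methyl ester with free C11–OH (lactone C4–C5(=O)–O–C9) | COC(=O)[C@]23OC(C)(C)C[C@@H](I)[C@H](OC2=O)[C@]3(C)CO
F9 | step 10 | triisopropylsilyl ether of F8 | COC(=O)[C@]23OC(C)(C)C[C@@H](I)[C@H](OC2=O)[C@]3(C)CO[Si](C(C)C)(C(C)C)C(C)C
F10 | step 10 | methyl ester of lactone acid 17 | COC(=O)[C@]23OC(C)(C)C=C[C@H](OC2=O)[C@]3(C)CO[Si](C(C)C)(C(C)C)C(C)C
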